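**Retrosynthetic overview**
1. Last operation (key step): BBr3 ionises the two 4-methoxybenzylic alcohols of an open indane diol. The C7a–O bond (dihydrobenzofuran) and the C7c–C14a bond (eight-membered ring) form in the same flask, which then cleaves all methyl ethers.
2. The diol comes from hydroxyl-directed hydrogenation of an indene C7b=C8b bond (sets C7b, C8b). Before that, a double transfer hydrogenation with dynamic kinetic resolution of a stereo-labile diketone sets C8a and C8c and is the only source of absolute configuration.
3. The diketone comes from a Larock indene carboannulation (C10c–C7b, C8b–C8c) of an iodo-deoxybenzoin with a diaryl alkyne. The alkyne was first joined to a second copy of the same deoxybenzoin by ketone α-arylation (C8a–C10b).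
4. Building blocks: one deoxybenzoin (from 4'-methoxyacetophenone, used twice) and a bromo-tolan from 2-bromo-3,5-dimethoxybenzaldehyde and 4-iodoanisole.
5. Ring order: indene five-membered ring (step 6), saturated to the indane (step 8), then dihydrofuran ring and eight-membered ring together (step 9).

Assumption: the SMILES defines (7aR,8aR,7bR,8bS,7cR,8cR) in oligostilbene locants, which are used for all intermediates (C7x = CH bearing a 4-oxyphenyl ring, C8x = CH bearing the 3,5-dioxyphenyl ring C9x–C14x; a = dihydrobenzofuran unit, b = unit whose resorcinol ring D is the benzofuran benzo ring, c = unit whose resorcinol ring B is the indane benzo ring).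

**Step 1**
Reactants: 1 4'-methoxyacetophenone; 2 1-bromo-3,5-dimethoxybenzene
Product: 3 2-(3,5-dimethoxyphenyl)-1-(4-methoxyphenyl)ethan-1-one (achiral)
Conditions: Pd2(dba)3 (1 mol %), Xantphos (2.4 mol %), NaOt-Bu (1.3 equiv), THF, 70 °C
Reagents that add atoms: none
Why: Palladium-catalysed ketone α-arylation (Buchwald–Hartwig type), in which the wide-bite-angle ligand and the more acidic, less reactive product enolate stop the reaction at mono-arylation; no stereocentre is formed.

**Step 2**
Reactants: 3 2-(3,5-dimethoxyphenyl)-1-(4-methoxyphenyl)ethan-1-one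
Product: 4 2-(2-iodo-3,5-dimethoxyphenyl)-1-(4-methoxyphenyl)ethan-1-one (achiral)
Conditions: NIS (1.05 equiv), CF3CO2H (10 mol %), MeCN, 0 to 23 °C
Reagents that add atoms: N-iodosuccinimide, O=C1CCC(=O)N1I
Why: Electrophilic aromatic iodination takes place on the far more electron-rich dimethoxy ring at C2, which is para to one methoxy group and ortho to the other and less hindered than the site between the two methoxy groups; no stereocentre is formed.

**Step 3**
Reactants: 5 2-bromo-3,5-dimethoxybenzaldehyde
Product: 6 2-bromo-1-ethynyl-3,5-dimethoxybenzene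
Conditions: dimethyl (1-diazo-2-oxopropyl)phosphonate (1.2 equiv), K2CO3 (2 equiv), MeOH, 23 °C
Reagents that add atoms: dimethyl (1-diazo-2-oxopropyl)phosphonate, CC(=O)C(=[N+]=[N-])P(=O)(OC)OC
Why: Seyferth–Gilbert homologation in the Ohira–Bestmann variant turns ArCHO into ArC≡CH under mild carbonate conditions that leave the aryl bromide untouched; no stereocentre is formed.

**Step 4**
Reactants: 6 2-bromo-1-ethynyl-3,5-dimethoxybenzene; 7 4-iodoanisole
Product: 8 2-bromo-1,5-dimethoxy-3-[(4-methoxyphenyl)ethynyl]benzene
Conditions: PdCl2(PPh3)2 (2 mol %), CuI (4 mol %), Et3N/THF (1:1), 23 °C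
Reagents that add atoms: none
Why: Sonogashira coupling, in which zerovalent palladium inserts into the C–I bond of 7 at room temperature much faster than into the hindered, electron-rich C–Br bond of 6, so the bromide is kept for the next step; no stereocentre is formed.

**Step 5**
Reactants: 8 2-bromo-1,5-dimethoxy-3-[(4-methoxyphenyl)ethynyl]benzene; 3 2-(3,5-dimethoxyphenyl)-1-(4-methoxyphenyl)ethan-1-one
Product: 9 2-(3,5-dimethoxyphenyl)-2-{2,4-dimethoxy-6-[(4-methoxyphenyl)ethynyl]phenyl}-1-(4-methoxyphenyl)ethan-1-one (racemic, C8a labile)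
Conditions: Pd(OAc)2 (5 mol %), P(t-Bu)3·HBF4 (10 mol %), NaOt-Bu (2.2 equiv), toluene, 80 °C
Reagents that add atoms: none
Why: Palladium-catalysed α-arylation of the deoxybenzoin enolate with the di-ortho-substituted bromide forges C8a–C10b, the triaryl ketone stays as its hindered enolate until work-up so no second arylation occurs, and C8a is formed racemic and configurationally labile, which is what step 7 requires.

**Step 6**
Reactants: 9 the alkynyl triaryl ketone from step 5; 4 2-(2-iodo-3,5-dimethoxyphenyl)-1-(4-methoxyphenyl)ethan-1-one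
Product: 10 2-{2-[1-(4-methoxybenzoyl)-4,6-dimethoxy-3-(4-methoxyphenyl)-1H-inden-2-yl]-4,6-dimethoxyphenyl}-2-(3,5-dimethoxyphenyl)-1-(4-methoxyphenyl)ethan-1-one (stereoisomer mixture; C8a and C8c, the indene C1, both labile)
Conditions: Pd(OAc)2 (10 mol %), K2CO3 (3 equiv), n-Bu4NCl (1 equiv), DMF, 100 °C; aq NH4Cl at 0 °C
Reagents that add atoms: none
Why: Larock carboannulation (indene synthesis), in which oxidative addition into the C–I bond of 4 is followed by syn-carbopalladation of the alkyne with the aryl group going to the less hindered alkyne carbon (the one bearing the 4-methoxyphenyl ring, palladium ending next to the di-ortho-substituted ring D), then carbonate-assisted formation of a six-membered palladacycle with the ketone α-carbon and reductive elimination close the five-membered ring, and cold protonation of the dienolate at the α-carbon returns the non-conjugated 1-aroylindene with C8c still labile.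

**Step 7**
Reactants: 10 the indenyl diketone from step 6
Product: 11 (1R,2R)-2-{2-[(1R)-1-[(R)-hydroxy(4-methoxyphenyl)methyl]-4,6-dimethoxy-3-(4-methoxyphenyl)-1H-inden-2-yl]-4,6-dimethoxyphenyl}-2-(3,5-dimethoxyphenyl)-1-(4-methoxyphenyl)ethan-1-ol, that is (7aR,8aR,7cR,8cR)
Conditions: RuCl(p-cymene)[(R,R)-TsDPEN] (5 mol %), HCO2H/Et3N (5:2), DMF, 40 °C
Reagents that add atoms: none
Why: Noyori–Ikariya asymmetric transfer hydrogenation with dynamic kinetic resolution at both ketones in one operation, in which each α-carbon racemises through its enol, the (R,R)-catalyst delivers hydride to the Si face of each aryl ketone, and Felkin–Anh attack anti to the bulkier α-substituent (the ring D side at both sites, which are local homologues) selects 8aR and 8cR.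

**Step 8**
Reactants: 11 the (7aR,8aR,7cR,8cR)-indenyl diol from step 7
Product: 12 (1R,2R)-2-{2-[(1S,2R,3R)-1-[(R)-hydroxy(4-methoxyphenyl)methyl]-4,6-dimethoxy-3-(4-methoxyphenyl)-2,3-dihydro-1H-inden-2-yl]-4,6-dimethoxyphenyl}-2-(3,5-dimethoxyphenyl)-1-(4-methoxyphenyl)ethan-1-ol, that is (7aR,8aR,7bR,8bR,7cR,8cS), with the two indane aryl groups cis and ring D trans to the C8c side chain
Conditions: [Ir(cod)(PCy3)(py)]PF6 (20 mol %), H2 (50 bar), CH2Cl2, 23 °C
Reagents that add atoms: none
Why: Hydroxyl-directed homogeneous hydrogenation, in which the C7c hydroxyl (homoallylic to the tetrasubstituted C7b=C8b bond) binds the cationic iridium centre so that both hydrogens are delivered to the face carrying the C7c carbinol, which makes H7b and H8b cis and places ring D trans to the C8c side chain (the C8c descriptor changes from R to S only through CIP priorities).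

**Step 9**
Reactants: 12 the (7aR,8aR,7bR,8bR,7cR,8cS)-indanyl diol from step 8
Product: 14 target (7aR,8aR,7bR,8bS,7cR,8cR), via octamethyl ether 13 (not isolated)
Conditions: BBr3 (15 equiv), CH2Cl2 (2 mM), −78 °C, 1 h, then 23 °C, 16 h; H2O quench at 0 °C
Reagents that add atoms: none
Why: Proposed new method: BBr3 ionises both 4-methoxybenzylic alcohols at −78 °C, the C7a cation is captured 5-exo by the neighbouring 11b-methoxy oxygen and bromide removes the methyl group from the oxonium ion (reversible closure, so the thermodynamic trans-2,3-diaryl dihydrobenzofuran with C7a R results), the C7c cation alkylates C14a (ortho and para to methoxy groups) to close the eight-membered ring with its aryl group anti to the indane benzo ring (C7c R, the rival five-membered closure onto ring D being blocked because it needs a cis 8b/8c relationship), and warming cleaves the remaining eight methyl ethers; the closest known chemistry is the Lewis-acid benzylic-cation Friedel–Crafts closure of seven-membered rings and the BBr3 demethylative cyclisations used for oligostilbenoids.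

**Compound list**
1 | 4'-methoxyacetophenone | COc1ccc(cc1)C(C)=O | starting material
2 | 1-bromo-3,5-dimethoxybenzene | COc1cc(Br)cc(OC)c1 | starting material
3 | 2-(3,5-dimethoxyphenyl)-1-(4-methoxyphenyl)ethan-1-one | COc1ccc(cc1)C(=O)Cc1cc(OC)cc(OC)c1 | intermediate
4 | 2-(2-iodo-3,5-dimethoxyphenyl)-1-(4-methoxyphenyl)ethan-1-one | COc1ccc(cc1)C(=O)Cc1cc(OC)cc(OC)c1I | intermediate
5 | 2-bromo-3,5-dimethoxybenzaldehyde | COc1cc(C=O)c(Br)c(OC)c1 | starting material
6 | 2-bromo-1-ethynyl-3,5-dimethoxybenzene | COc1cc(C#C)c(Br)c(OC)c1 | intermediate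
7 | 4-iodoanisole | COc1ccc(I)cc1 | starting material
8 | 2-bromo-1,5-dimethoxy-3-[(4-methoxyphenyl)ethynyl]benzene | COc1ccc(cc1)C#Cc1cc(OC)cc(OC)c1Br | intermediate
9 | 2-(3,5-dimethoxyphenyl)-2-{2,4-dimethoxy-6-[(4-methoxyphenyl)ethynyl]phenyl}-1-(4-methoxyphenyl)ethan-1-one, racemic, C8a labile | COc1ccc(cc1)C#Cc1cc(OC)cc(OC)c1C(c1cc(OC)cc(OC)c1)C(=O)c1ccc(OC)cc1 | intermediate
10 | indenyl diketone (1-aroyl-1H-indene; C8a and C8c labile, no configuration assigned) | COc1ccc(cc1)C2=C(c3cc(OC)cc(OC)c3C(c3cc(OC)cc(OC)c3)C(=O)c3ccc(OC)cc3)C(C(=O)c3ccc(OC)cc3)c3cc(OC)cc(OC)c23 | intermediate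
11 | (7aR,8aR,7cR,8cR)-indenyl diol | COc1ccc(cc1)C2=C(c3cc(OC)cc(OC)c3[C@@H](c3cc(OC)cc(OC)c3)[C@@H](O)c3ccc(OC)cc3)[C@H]([C@@H](O)c3ccc(OC)cc3)c3cc(OC)cc(OC)c23 | intermediate
12 | (7aR,8aR,7bR,8bR,7cR,8cS)-indanyl diol | COc1ccc(cc1)[C@@H]2c3c(OC)cc(OC)cc3[C@@H]([C@@H](O)c3ccc(OC)cc3)[C@@H]2c3cc(OC)cc(OC)c3[C@@H](c3cc(OC)cc(OC)c3)[C@@H](O)c3ccc(OC)cc3 | intermediate
13 | octamethyl ether of the target, (7aR,8aR,7bR,8bS,7cR,8cR) | COc1ccc([C@@H]2c3c(OC)cc(OC)cc3[C@H]3[C@H](c4ccc(OC)cc4)c4c(OC)cc(OC)cc4[C@@H]4c5c(cc(OC)cc5[C@H]23)O[C@H]4c2ccc(OC)cc2)cc1 | intermediate (not isolated)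
14 | target, (7aR,8aR,7bR,8bS,7cR,8cR) | Oc1ccc([C@@H]2c3c(O)cc(O)cc3[C@H]3[C@H](c4ccc(O)cc4)c4c(O)cc(O)cc4[C@@H]4c5c(cc(O)cc5[C@H]23)O[C@H]4c2ccc(O)cc2)cc1 | target

**Step count**
Total steps: 9. Longest linear sequence: 7 (steps 3, 4, 5, 6, 7, 8, 9, starting from 5).

**Three steps most likely to fail**

Step 9. The eight-membered ring must close faster than E1 loss and re-addition of H8c, which would epimerise C8c and divert material into a pallidol-type diquinane. It must also beat a 1,2-hydride shift at the C7a cation, which would scramble C8a. The fallback sets out from 12 and returns at 13. With BCl3 (2.2 equiv) at −78 °C only the fast dihydrofuran closure is allowed to go to completion, and the C7c alcohol is collected as the benzylic chloride F5. F5 is then ionised under buffered, non-acidic conditions (AgOTf, 2,6-di-tert-butylpyridine, HFIP, −40 °C, high dilution), so that no free acid can epimerise C8c while the eight-membered ring closes to give 13, now isolated and purified. A separate BBr3 treatment of 13 then gives 14.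

Step 8. A tetrasubstituted, triaryl-substituted alkene may not bind the iridium catalyst. The fallback sets out from 10 and returns at 12. DBU moves the double bond of 10 into conjugation with the ketone, and H2 over Pd/C adds to this enone from the face away from the C7b aryl group (as in the cis-selective hydrogenation of 2,3-diarylindenones). DBU then equilibrates C8c to the trans arrangement, giving the saturated diketone F3 with the correct relative indane configuration but racemic. Transfer hydrogenation of F3 with the step 7 catalyst still resolves C8a dynamically but cannot correct the fixed indane. It therefore gives 12 together with the diastereomer F4 that carries the antipodal indane; chromatography returns 12 in at most 50 % yield.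

Step 7. Two hindered ketones must both undergo dynamic kinetic resolution with one catalyst antipode. The α,α-diaryl ketone may be slow, the sense at each site rests on a Felkin–Anh argument, and 10 can drift to its conjugated 3-aroyl tautomer. The fallback sets out from 9 and returns at 11, and reduces the ketones one at a time so each resolution can be tuned separately, with different catalyst antipodes if needed. Transfer hydrogenation of 9 gives the alkynyl alcohol F1. Larock carboannulation of F1 with 4 under the step 6 conditions gives the hydroxy ketone F2, in which only C8c is labile. A second transfer hydrogenation of F2 gives 11.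

**Further compounds**
F1 | step 7 | (7aR,8aR)-alkynyl alcohol, 9 with the ketone reduced | COc1ccc(cc1)C#Cc1cc(OC)cc(OC)c1[C@@H](c1cc(OC)cc(OC)c1)[C@@H](O)c1ccc(OC)cc1
F2 | step 7 | (7aR,8aR)-hydroxy ketone, 10 with only the C7a ketone reduced, C8c labile | COc1ccc(cc1)C2=C(c3cc(OC)cc(OC)c3[C@@H](c3cc(OC)cc(OC)c3)[C@@H](O)c3ccc(OC)cc3)C(C(=O)c3ccc(OC)cc3)c3cc(OC)cc(OC)c23
F3 | step 8 | saturated indanyl diketone, racemic, indane aryl groups cis and aroyl trans to ring D (enantiomer leading to 12 drawn), C8a labile | COc1ccc(cc1)[C@@H]2c3c(OC)cc(OC)cc3[C@@H](C(=O)c3ccc(OC)cc3)[C@@H]2c3cc(OC)cc(OC)c3C(c3cc(OC)cc(OC)c3)C(=O)c3ccc(OC)cc3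
F4 | step 8 | diastereomer of 12 with the antipodal indane stereotriad | COc1ccc(cc1)[C@H]2c3c(OC)cc(OC)cc3[C@H]([C@@H](O)c3ccc(OC)cc3)[C@H]2c3cc(OC)cc(OC)c3[C@@H](c3cc(OC)cc(OC)c3)[C@@H](O)c3ccc(OC)cc3
F5 | step 9 | C7c benzylic chloride with the trans-dihydrobenzofuran closed (7aR,8aR,7bR,8bR,8cS; C7c epimer mixture) | COc1ccc(cc1)[C@@H]2c3c(OC)cc(OC)cc3[C@@H](C(Cl)c4ccc(OC)cc4)[C@@H]2c5cc(OC)cc6O[C@@H](c7ccc(OC)cc7)[C@H](c8cc(OC)cc(OC)c8)c56
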